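**Retrosynthetic overview**
- Target ⇐ global hydrogenolysis of a tris-benzyl ether (two aryl OBn, one CH2OBn).
- Tertiary carbinol ⇐ addition of a 3,4-dimethoxybenzyl Grignard reagent to a 2,3-cis oxolan-3-one, anti to both ring substituents.
- Ketone ⇐ oxidation of a relay secondary alcohol; aryl-bearing centre ⇐ aryllithium addition to a lactone, then hemiketal reduction with hydride entering trans to CH2OBn.
- CH2O-bearing centre ⇐ trans-selective dianion alkylation of (S)-3-hydroxy-γ-butyrolactone with benzyl chloromethyl ether.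
- Rings: none is built. The single oxolane ring is the lactone ring of the chiral-pool starting material, carried through (the lactone C=O becomes the aryl-bearing carbon).

Assumption: the benzyl-protected bromocatechol and 3,4-dimethoxybenzyl chloride are taken as purchasable.

**Step 1**
Reactants: 1 (S)-3-hydroxy-γ-butyrolactone [(4S)-4-hydroxyoxolan-2-one]; 2 benzyl chloromethyl ether
Product: 4 (3S,4S)-3-[(benzyloxy)methyl]-4-hydroxyoxolan-2-one, via dilithium enolate-alkoxide 3 (not isolated)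
Conditions: LiN(iPr)2 (2.2 equiv), THF, −78 °C, 1 h; 2 (1.1 equiv), −78 → −45 °C; aq. NH4Cl
Reagents that add atoms: benzyl chloromethyl ether (2), ClCOCc1ccccc1
Why: Fráter–Seebach-type dianion alkylation, in which the electrophile attacks the rigid lactone enolate on the face opposite the neighbouring lithium alkoxide, so the new centre is set 3,4-trans (3S) by substrate control and the alkoxide cannot be lost by β-elimination.

**Step 2**
Reactants: 4 (3S,4S)-3-[(benzyloxy)methyl]-4-hydroxyoxolan-2-one; 5 4-bromo-1,2-bis(benzyloxy)benzene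
Product: 7 (3S,4S)-2-[3,4-bis(benzyloxy)phenyl]-3-[(benzyloxy)methyl]oxolane-2,4-diol (hemiketal mixture at C2), via aryllithium 6 (not isolated)
Conditions: 5, n-BuLi (2.3 equiv each), THF, −78 °C, 30 min; then 4, −78 °C, 1 h; aq. NH4Cl at −78 °C
Reagents that add atoms: 4-bromo-1,2-bis(benzyloxy)benzene (5), Brc1ccc(OCc2ccccc2)c(OCc2ccccc2)c1
Why: Bromine–lithium exchange followed by aryllithium addition to the lactone carbonyl stops at the hemiketal at −78 °C (C-aryl glycoside tactic); the first equivalent only deprotonates the hydroxyl, whose alkoxide blocks β-elimination, and no lasting stereocentre is formed.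

**Step 3**
Reactants: 7 (3S,4S)-2-[3,4-bis(benzyloxy)phenyl]-3-[(benzyloxy)methyl]oxolane-2,4-diol
Product: 9 (3S,4S,5R)-5-[3,4-bis(benzyloxy)phenyl]-4-[(benzyloxy)methyl]oxolan-3-ol, via oxocarbenium ion 8 (not isolated)
Conditions: Et3SiH (5 equiv), BF3·OEt2 (3 equiv), CH2Cl2, −78 → −40 °C; aq. NaHCO3
Reagents that add atoms: none
Why: Ionic hydrogenation of a hemiketal, in which the silane hydride enters the cyclic oxocarbenium ion trans to the adjacent CH2OBn group and cis to the ring hydroxyl (two reinforcing preferences), placing the aryl group cis to CH2OBn (5R).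

**Step 4**
Reactants: 9 (3S,4S,5R)-5-[3,4-bis(benzyloxy)phenyl]-4-[(benzyloxy)methyl]oxolan-3-ol
Product: 10 (4R,5R)-5-[3,4-bis(benzyloxy)phenyl]-4-[(benzyloxy)methyl]oxolan-3-one
Conditions: Dess–Martin periodinane (1.3 equiv), NaHCO3, CH2Cl2, 0 °C → rt; used at once
Reagents that add atoms: none
Why: Dess–Martin oxidation under buffered, non-basic conditions removes the relay carbinol centre without epimerising the α-centre of the base-sensitive 2,3-cis ketone.

**Step 5**
Reactants: 10 (4R,5R)-5-[3,4-bis(benzyloxy)phenyl]-4-[(benzyloxy)methyl]oxolan-3-one; 11 3,4-dimethoxybenzyl chloride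
Product: 13 (3R,4R,5R)-5-[3,4-bis(benzyloxy)phenyl]-4-[(benzyloxy)methyl]-3-[(3,4-dimethoxyphenyl)methyl]oxolan-3-ol, via benzylic Grignard reagent 12 (not isolated)
Conditions: 11, Mg, THF, 0 °C, slow addition; then 10, anhydrous CeCl3 (1.5 equiv), THF, −78 °C, add 12 (2 equiv), −78 → −40 °C; aq. NH4Cl
Reagents that add atoms: 3,4-dimethoxybenzyl chloride (11), COc1ccc(CCl)cc1OC
Why: CeCl3-promoted Grignard 1,2-addition, in which the benzyl nucleophile attacks the ring ketone from the face opposite the cis CH2OBn and aryl groups (steric approach control), setting the tertiary carbinol with OH cis to both (3R) while the oxophilic additive suppresses enolisation.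

**Step 6**
Reactants: 13 (3R,4R,5R)-5-[3,4-bis(benzyloxy)phenyl]-4-[(benzyloxy)methyl]-3-[(3,4-dimethoxyphenyl)methyl]oxolan-3-ol
Product: 14 (3R,4R,5R)-5-(3,4-dihydroxyphenyl)-3-[(3,4-dimethoxyphenyl)methyl]-4-(hydroxymethyl)oxolan-3-ol
Conditions: H2 (1 atm), 10% Pd/C, EtOAc–MeOH (1:1), rt, stopped at full conversion
Reagents that add atoms: none
Why: Catalytic hydrogenolysis cleaves the two aryl benzyl ethers and the alkyl benzyl ether under neutral conditions, touching no stereocentre and leaving the cyclic benzylic ether, tertiary alcohol and methyl ethers intact.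

**Compound list**
1 | (S)-3-hydroxy-γ-butyrolactone, (4S)-4-hydroxyoxolan-2-one | O=C1C[C@H](O)CO1 | starting material
2 | benzyl chloromethyl ether | ClCOCc1ccccc1 | starting material
3 | dilithium enolate-alkoxide of 1 (not isolated) | [Li]OC1=C[C@H](O[Li])CO1 | intermediate
4 | (3S,4S)-3-[(benzyloxy)methyl]-4-hydroxyoxolan-2-one (3,4-trans) | O=C1[C@@H](COCc2ccccc2)[C@H](O)CO1 | intermediate
5 | 4-bromo-1,2-bis(benzyloxy)benzene | Brc1ccc(OCc2ccccc2)c(OCc2ccccc2)c1 | starting material
6 | [3,4-bis(benzyloxy)phenyl]lithium (not isolated) | [Li]c1ccc(OCc2ccccc2)c(OCc2ccccc2)c1 | intermediate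
7 | (3S,4S)-2-[3,4-bis(benzyloxy)phenyl]-3-[(benzyloxy)methyl]oxolane-2,4-diol (hemiketal, C2 mixture, equilibrates with its open-chain hydroxy ketone) | O[C@@H]1COC(O)(c2ccc(OCc3ccccc3)c(OCc3ccccc3)c2)[C@H]1COCc1ccccc1 | intermediate
8 | (3S,4S)-5-[3,4-bis(benzyloxy)phenyl]-4-[(benzyloxy)methyl]-3-hydroxy-3,4-dihydro-2H-furan-1-ium, oxocarbenium ion (not isolated) | O[C@@H]1C[O+]=C(c2ccc(OCc3ccccc3)c(OCc3ccccc3)c2)[C@H]1COCc1ccccc1 | intermediate
9 | (3S,4S,5R)-5-[3,4-bis(benzyloxy)phenyl]-4-[(benzyloxy)methyl]oxolan-3-ol (aryl and CH2OBn cis, OH trans to both) | O[C@@H]1CO[C@@H](c2ccc(OCc3ccccc3)c(OCc3ccccc3)c2)[C@H]1COCc1ccccc1 | intermediate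
10 | (4R,5R)-5-[3,4-bis(benzyloxy)phenyl]-4-[(benzyloxy)methyl]oxolan-3-one (cis) | O=C1CO[C@@H](c2ccc(OCc3ccccc3)c(OCc3ccccc3)c2)[C@H]1COCc1ccccc1 | intermediate
11 | 3,4-dimethoxybenzyl chloride, 4-(chloromethyl)-1,2-dimethoxybenzene | COc1ccc(CCl)cc1OC | starting material
12 | (3,4-dimethoxybenzyl)magnesium chloride (not isolated) | COc1ccc(C[Mg]Cl)cc1OC | intermediate
13 | (3R,4R,5R)-5-[3,4-bis(benzyloxy)phenyl]-4-[(benzyloxy)methyl]-3-[(3,4-dimethoxyphenyl)methyl]oxolan-3-ol | COc1ccc(C[C@]2(O)CO[C@@H](c3ccc(OCc4ccccc4)c(OCc4ccccc4)c3)[C@H]2COCc2ccccc2)cc1OC | intermediate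
14 | (3R,4R,5R)-5-(3,4-dihydroxyphenyl)-3-[(3,4-dimethoxyphenyl)methyl]-4-(hydroxymethyl)oxolan-3-ol (aryl, CH2OH and OH all cis) | COc1ccc(C[C@]2(O)CO[C@@H](c3ccc(O)c(O)c3)[C@H]2CO)cc1OC | target

**Totals**
Total step count: 6. Longest linear sequence: 6 steps (1 → 14).

**Three steps most likely to fail**

Step 5. The risks are Wurtz coupling when making 12, and enolisation of 10 followed by epimerisation or ring-opening β-elimination. The fallback sets out from 10 and comes back at 13. Chloromethyllithium F5 is generated in the presence of 10 from ICH2Cl and MeLi·LiBr (THF, −78 °C). This weakly basic carbenoid adds to the ketone, like the benzyl reagent, trans to the two ring substituents. It gives chlorohydrin (3R,4R,5R)-5-[3,4-bis(benzyloxy)phenyl]-4-[(benzyloxy)methyl]-3-(chloromethyl)oxolan-3-ol F6 as its lithium alkoxide. On warming to rt this closes to spiro-epoxide (3S,6R,7R)-6-[3,4-bis(benzyloxy)phenyl]-7-[(benzyloxy)methyl]-1,5-dioxaspiro[2.4]heptane F7. Copper-catalysed opening of the epoxide at its CH2 carbon with commercial (3,4-dimethoxyphenyl)magnesium bromide (CuBr·SMe2 10 mol %, THF, −30 → 0 °C) then makes the aryl–CH2 bond instead of the CH2–carbinol bond. This gives 13 with the same configuration at the carbinol carbon.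

Step 2. The risks are enolisation of 4 and double addition of 6 to the unprotected hydroxy lactone. The fallback sets out from 4 and comes back at 7. Lactone 4 is opened with MeNH(OMe)·HCl and AlMe3 (CH2Cl2, 0 °C) to the Weinreb amide (2S,3S)-2-[(benzyloxy)methyl]-3,4-dihydroxy-N-methoxy-N-methylbutanamide F2. Its diol is capped at once with 2,2-dimethoxypropane and pyridinium p-toluenesulfonate to give (2S)-3-(benzyloxy)-2-[(4S)-2,2-dimethyl-1,3-dioxolan-4-yl]-N-methoxy-N-methylpropanamide F3. Aryllithium 6 (1.2 equiv, THF, −78 °C) then gives, through the chelated tetrahedral intermediate and without over-addition, the ketone (2S)-1-[3,4-bis(benzyloxy)phenyl]-3-(benzyloxy)-2-[(4S)-2,2-dimethyl-1,3-dioxolan-4-yl]propan-1-one F4. Finally, 80% aqueous AcOH at rt removes the acetonide, and the freed open-chain form closes to hemiketal 7.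

Step 1. The risks are O- versus C-alkylation and a modest yield with the very reactive chloromethyl ether. The fallback sets out from 1 and comes back at 4. Dianion 3 is trapped instead with formaldehyde (paraformaldehyde as source, THF, −78 °C) in an aldol reaction. With the same trans facial bias this gives (3S,4S)-4-hydroxy-3-(hydroxymethyl)oxolan-2-one F1. Its primary hydroxyl is then benzylated selectively with BnBr and Ag2O in CH2Cl2 (mono-benzylation of a diol at the less hindered oxygen), which delivers 4.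

**Further compounds**
F1 | step 1 | (3S,4S)-4-hydroxy-3-(hydroxymethyl)oxolan-2-one | O=C1[C@@H](CO)[C@H](O)CO1
F2 | step 2 | (2S,3S)-2-[(benzyloxy)methyl]-3,4-dihydroxy-N-methoxy-N-methylbutanamide | CON(C)C(=O)[C@@H](COCc1ccccc1)[C@H](O)CO
F3 | step 2 | (2S)-3-(benzyloxy)-2-[(4S)-2,2-dimethyl-1,3-dioxolan-4-yl]-N-methoxy-N-methylpropanamide | CON(C)C(=O)[C@@H](COCc1ccccc1)[C@H]1COC(C)(C)O1
F4 | step 2 | (2S)-1-[3,4-bis(benzyloxy)phenyl]-3-(benzyloxy)-2-[(4S)-2,2-dimethyl-1,3-dioxolan-4-yl]propan-1-one | O=C(c1ccc(OCc2ccccc2)c(OCc2ccccc2)c1)[C@@H](COCc1ccccc1)[C@H]1COC(C)(C)O1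
F5 | step 5 | chloromethyllithium | [Li]CCl
F6 | step 5 | (3R,4R,5R)-5-[3,4-bis(benzyloxy)phenyl]-4-[(benzyloxy)methyl]-3-(chloromethyl)oxolan-3-ol | ClC[C@]1(O)CO[C@@H](c2ccc(OCc3ccccc3)c(OCc3ccccc3)c2)[C@H]1COCc1ccccc1
F7 | step 5 | (3S,6R,7R)-6-[3,4-bis(benzyloxy)phenyl]-7-[(benzyloxy)methyl]-1,5-dioxaspiro[2.4]heptane | C1[C@]2(O1)CO[C@@H](c3ccc(OCc4ccccc4)c(OCc4ccccc4)c3)[C@H]2COCc2ccccc2
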